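Numbering: the side chain on C8 of flavanone ring A is C1'–C9'. Everything rests on the C2'–C3' bond, formed by a ketal-type Claisen rearrangement. The feature exploited is the γ,δ-unsaturated carbinol O–C1'–C2'–C3'(aryl)–C4'=C5': at the ketone level it is the retron of a [3,3] shift of an allyl vinyl ether with oxygen on C5'. In one operation an 8-(1-ethoxyvinyl)chromone and a (3R,5S)-1,7-diarylhept-1-ene-3,5-diol 5-silyl ether are joined; the C5'–O stereocentre is relayed to C3' and the E-alkene is set. Reduction of the C1' ketone, asymmetric 1,4-arylation of the chromone (ring B, C2) and desilylation finish the route.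

Key step: step 10

Abbreviations: TBS = tert-butyldimethylsilyl, TIPS = triisopropylsilyl, Teoc = 2-(trimethylsilyl)ethoxycarbonyl, Ipc = isopinocampheyl.
Assumption 1: the dienolate made with (−)-Ipc2BCl is taken to attack the Re face of aldehyde 10 (giving 5S); if a first run shows the opposite sense, the (+)-reagent is used.
Assumption 2: (S)-MeO-F12-BIPHEP is taken to give the 2S flavanone, by analogy with (S)-configured biaryl diphosphines and cyclohexenone; if a model chromone shows the opposite sense, the (R)-ligand is used.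

Step 1
Reactants: 1 1-(2,4-dihydroxy-6-methoxyphenyl)ethanone
Product: 2 1-[2-hydroxy-6-methoxy-4-(TIPSO)phenyl]ethanone
Conditions: TIPSCl (1.05 equiv), imidazole, DMF, 0 → 23 °C
Reagents that add atoms: triisopropylsilyl chloride, CC(C)[Si](Cl)(C(C)C)C(C)C
Why: Silyl ether formation should be selective for the 4-OH because the 2-OH is tied up in a hydrogen bond to the acetyl carbonyl.

Step 2
Reactants: 2 1-[2-hydroxy-6-methoxy-4-(TIPSO)phenyl]ethanone
Product: 3 1-[2-hydroxy-3-iodo-6-methoxy-4-(TIPSO)phenyl]ethanone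
Conditions: NIS (1.05 equiv), TFA (10 mol %), MeCN, 0 °C
Reagents that add atoms: N-iodosuccinimide, O=C1CCC(=O)N1I
Why: Electrophilic aromatic iodination should go ortho to the free phenol at C3 (the future C8), as is usual for 2-hydroxy-4,6-dialkoxyacetophenones, C5 being flanked by two alkoxy groups.

Step 3
Reactants: 3 1-[2-hydroxy-3-iodo-6-methoxy-4-(TIPSO)phenyl]ethanone
Product: 5 8-iodo-5-methoxy-7-(TIPSO)chromen-4-one, via enaminone 4 (not isolated)
Conditions: DMF-DMA, toluene, 90 °C; then conc. HCl, CH2Cl2, 23 °C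
Reagents that add atoms: N,N-dimethylformamide dimethyl acetal, COC(OC)N(C)C
Why: Enaminone chromone synthesis: condensation at the acetyl methyl group, then acid-mediated 6-endo addition of the phenol and loss of dimethylamine, closes the pyranone ring with iodine fixed at C8.

Step 4
Reactants: 5 8-iodo-5-methoxy-7-(TIPSO)chromen-4-one; 6 tributyl(1-ethoxyvinyl)stannane
Product: 7 8-(1-ethoxyvinyl)-5-methoxy-7-(TIPSO)chromen-4-one
Conditions: Pd(PPh3)4 (5 mol %), toluene, 100 °C; chromatography on Et3N-deactivated silica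
Reagents that add atoms: none
Why: Stille cross-coupling of the aryl iodide with the α-alkoxyvinylstannane installs C1' and C2' directly at the enol ether level needed for the exchange in step 10.

Step 5
Reactants: 8 tert-butyl(4-iodophenoxy)dimethylsilane; 9 allyl alcohol
Product: 10 3-[4-(TBSO)phenyl]propanal
Conditions: Pd(OAc)2 (3 mol %), Bu4NCl, NaHCO3, DMF, 40 °C
Reagents that add atoms: none
Why: Mizoroki–Heck arylation of allyl alcohol under tetraalkylammonium chloride conditions gives the 3-arylpropanal by β-hydride elimination towards oxygen and enol tautomerisation.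

Step 6
Reactants: 11 (E)-4-(4-hydroxyphenyl)but-3-en-2-one
Product: 12 (E)-4-(4-TeocO-phenyl)but-3-en-2-one
Conditions: Teoc-OSu, Et3N, DMAP (cat.), CH2Cl2, 23 °C
Reagents that add atoms: N-[2-(trimethylsilyl)ethoxycarbonyloxy]succinimide, C[Si](C)(C)CCOC(=O)ON1C(=O)CCC1=O
Why: O-Acylation of the phenol gives an aryl carbonate that is fluoride-labile like the silyl ethers and, being electron-withdrawing, should later suppress ionisation of the cinnamyl C–O bond.

Step 7
Reactants: 12 (E)-4-(4-TeocO-phenyl)but-3-en-2-one; 10 3-[4-(TBSO)phenyl]propanal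
Product: 15 (1E,5S)-5-hydroxy-7-(4-TBSO-phenyl)-1-(4-TeocO-phenyl)hept-1-en-3-one, via boron dienolate 13 (not isolated), via boron aldolate 14 (not isolated)
Conditions: (−)-Ipc2BCl, Et3N, Et2O, −78 → 0 °C; then 10, −78 → −20 °C; H2O2, pH 7 buffer, MeOH, 0 °C
Reagents that add atoms: none
Why: Asymmetric boron aldol reaction in which the kinetic dienolate of the methyl ketone adds to the aldehyde under control of the isopinocampheyl ligands to set C5 (S); any minor enantiomer becomes a separable diastereomer after step 9.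

Step 8
Reactants: 15 (1E,5S)-5-hydroxy-7-(4-TBSO-phenyl)-1-(4-TeocO-phenyl)hept-1-en-3-one
Product: 16 (1E,5S)-5-(TBSO)-7-(4-TBSO-phenyl)-1-(4-TeocO-phenyl)hept-1-en-3-one
Conditions: TBSOTf, 2,6-lutidine, CH2Cl2, −78 °C
Reagents that add atoms: tert-butyldimethylsilyl triflate, CC(C)(C)[Si](C)(C)OS(=O)(=O)C(F)(F)F
Why: Silyl ether formation with the triflate and a hindered base at low temperature should protect the β-hydroxy ketone without retro-aldol cleavage or elimination.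

Step 9
Reactants: 16 (1E,5S)-5-(TBSO)-7-(4-TBSO-phenyl)-1-(4-TeocO-phenyl)hept-1-en-3-one
Product: 17 (1E,3R,5S)-5-(TBSO)-7-(4-TBSO-phenyl)-1-(4-TeocO-phenyl)hept-1-en-3-ol
Conditions: (S)-Me-CBS (20 mol %), catecholborane, toluene, −78 °C
Reagents that add atoms: none
Why: Corey–Bakshi–Shibata reduction with the styrenyl group as the large substituent should give clean 1,2-reduction and set C3 (R, the future C5'–O centre) under reagent control, giving the anti-1,3-diol monoether.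

Step 10
Reactants: 7 8-(1-ethoxyvinyl)-5-methoxy-7-(TIPSO)chromen-4-one; 17 (1E,3R,5S)-5-(TBSO)-7-(4-TBSO-phenyl)-1-(4-TeocO-phenyl)hept-1-en-3-ol
Product: 20 8-[(3R,4E,7S)-7-(TBSO)-9-(4-TBSO-phenyl)-3-(4-TeocO-phenyl)non-4-enoyl]-5-methoxy-7-(TIPSO)chromen-4-one, via mixed ketal 18 (not isolated), via allyl vinyl ether 19 (not isolated)
Conditions: 7 (1.3 equiv), 2,4-dinitrophenol (10 mol %), 5 Å MS, toluene, 60 °C; then xylenes, 135 °C
Reagents that add atoms: none
Why: The weak acid adds alcohol 17 to enol ether 7 to give mixed ketal 18, loss of ethanol (taken up by the sieves) gives allyl vinyl ether 19, and a concerted suprafacial [3,3] shift forms C2'–C3' while the C5'–O bond breaks and the C1' ketone appears. The closest known reaction type is the Saucy–Marbet/Johnson ketal Claisen rearrangement of allylic alcohols with 2-alkoxypropenes or ketone ketals. No ring is closed; the shift passes through a six-membered chair transition state. C3' (R) is set by 1,3-chirality transfer from the (3R) carbinol of 17: with the C6' chain equatorial the new bond forms on the alkene face from which oxygen departs, and the same chair gives the E-C4'=C5' alkene. The step needs the concerted path to outrun ionisation of the cinnamyl C–O bond (1,3-shift, racemisation); the electron-withdrawing carbonate on that aryl ring, the weak acid and the 2-aryl group on the vinyl ether (which penalises an axial C6' chain) are there to secure this.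

Step 11
Reactants: 20 8-[(3R,4E,7S)-7-(TBSO)-9-(4-TBSO-phenyl)-3-(4-TeocO-phenyl)non-4-enoyl]-5-methoxy-7-(TIPSO)chromen-4-one
Product: 21 8-[(1S,3R,4E,7S)-7-(TBSO)-9-(4-TBSO-phenyl)-1-hydroxy-3-(4-TeocO-phenyl)non-4-enyl]-5-methoxy-7-(TIPSO)chromen-4-one
Conditions: (R)-Me-CBS (50 mol %), catecholborane, toluene, −40 → −20 °C; MeOH, pH 7 buffer
Reagents that add atoms: none
Why: Corey–Bakshi–Shibata reduction with the di-ortho-substituted aryl as the large group should set C1' (S) under reagent control, while the γ-pyranone carbonyl (a vinylogous ester) and the isolated alkene are inert to catecholborane.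

Step 12
Reactants: 21 8-[(1S,3R,4E,7S)-7-(TBSO)-9-(4-TBSO-phenyl)-1-hydroxy-3-(4-TeocO-phenyl)non-4-enyl]-5-methoxy-7-(TIPSO)chromen-4-one; 22 4-(TBSO)phenylboronic acid
Product: 23 (2S)-8-[(1S,3R,4E,7S)-7-(TBSO)-9-(4-TBSO-phenyl)-1-hydroxy-3-(4-TeocO-phenyl)non-4-enyl]-5-methoxy-2-(4-TBSO-phenyl)-7-(TIPSO)chroman-4-one
Conditions: [Rh(OH)(cod)]2 (2.5 mol %), (S)-MeO-F12-BIPHEP (5.5 mol %), 22 (3 equiv), toluene/H2O (10:1), 40 °C
Reagents that add atoms: none
Why: Rh-catalysed asymmetric 1,4-addition of an arylboronic acid to the chromone (Hayashi–Miyaura type) should form the flavanone and set C2 (S) under ligand control, remote from the side-chain stereocentres.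

Step 13
Reactants: 23 (2S)-8-[(1S,3R,4E,7S)-7-(TBSO)-9-(4-TBSO-phenyl)-1-hydroxy-3-(4-TeocO-phenyl)non-4-enyl]-5-methoxy-2-(4-TBSO-phenyl)-7-(TIPSO)chroman-4-one
Product: 24 (2S)-7-hydroxy-8-[(1S,3R,4E,7S)-1,7-dihydroxy-3,9-bis(4-hydroxyphenyl)non-4-enyl]-2-(4-hydroxyphenyl)-5-methoxychroman-4-one
Conditions: TBAF, AcOH (1:1, excess), THF, 0 → 40 °C; pH 7 work-up
Reagents that add atoms: none
Why: Fluoride-mediated desilylation buffered with acetic acid should remove the four silyl ethers and fragment the 2-(trimethylsilyl)ethyl carbonate without exposing the base-labile flavanone C2 centre or the acid-labile benzylic C1' alcohol to harsh conditions.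

Compound list
1 | 1-(2,4-dihydroxy-6-methoxyphenyl)ethanone | CC(=O)c1c(O)cc(O)cc1OC | starting material
2 | 1-[2-hydroxy-6-methoxy-4-(triisopropylsilyloxy)phenyl]ethanone | CC(=O)c1c(O)cc(O[Si](C(C)C)(C(C)C)C(C)C)cc1OC | intermediate
3 | 1-[2-hydroxy-3-iodo-6-methoxy-4-(triisopropylsilyloxy)phenyl]ethanone | CC(=O)c1c(O)c(I)c(O[Si](C(C)C)(C(C)C)C(C)C)cc1OC | intermediate
4 | (E)-3-(dimethylamino)-1-[2-hydroxy-3-iodo-6-methoxy-4-(triisopropylsilyloxy)phenyl]prop-2-en-1-one (enaminone, not isolated) | CN(C)/C=C/C(=O)c1c(O)c(I)c(O[Si](C(C)C)(C(C)C)C(C)C)cc1OC | intermediate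
5 | 8-iodo-5-methoxy-7-(triisopropylsilyloxy)chromen-4-one | COc1cc(O[Si](C(C)C)(C(C)C)C(C)C)c(I)c2occc(=O)c12 | intermediate
6 | tributyl(1-ethoxyvinyl)stannane | CCCC[Sn](CCCC)(CCCC)C(=C)OCC | starting material
7 | 8-(1-ethoxyvinyl)-5-methoxy-7-(triisopropylsilyloxy)chromen-4-one | CCOC(=C)c1c(O[Si](C(C)C)(C(C)C)C(C)C)cc(OC)c2c(=O)ccoc12 | intermediate
8 | tert-butyl(4-iodophenoxy)dimethylsilane | CC(C)(C)[Si](C)(C)Oc1ccc(I)cc1 | starting material
9 | allyl alcohol | C=CCO | starting material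
10 | 3-[4-(tert-butyldimethylsilyloxy)phenyl]propanal | CC(C)(C)[Si](C)(C)Oc1ccc(CCC=O)cc1 | intermediate
11 | (E)-4-(4-hydroxyphenyl)but-3-en-2-one | CC(=O)/C=C/c1ccc(O)cc1 | starting material
12 | 4-[(E)-3-oxobut-1-enyl]phenyl 2-(trimethylsilyl)ethyl carbonate | CC(=O)/C=C/c1ccc(OC(=O)OCC[Si](C)(C)C)cc1 | intermediate
13 | diisopinocampheylboron dienolate of 12 (not isolated) | C=C(/C=C/c1ccc(OC(=O)OCC[Si](C)(C)C)cc1)OB([C@@H]1C[C@@H]2C[C@H]([C@H]1C)C2(C)C)[C@@H]1C[C@@H]2C[C@H]([C@H]1C)C2(C)C | intermediate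
14 | diisopinocampheylboron aldolate of 15 (not isolated) | C[Si](C)(C)CCOC(=O)Oc1ccc(/C=C/C(=O)C[C@@H](OB([C@@H]2C[C@@H]3C[C@H]([C@H]2C)C3(C)C)[C@@H]2C[C@@H]3C[C@H]([C@H]2C)C3(C)C)CCc2ccc(O[Si](C)(C)C(C)(C)C)cc2)cc1 | intermediate
15 | 4-[(1E,5S)-7-[4-(tert-butyldimethylsilyloxy)phenyl]-5-hydroxy-3-oxohept-1-enyl]phenyl 2-(trimethylsilyl)ethyl carbonate | C[Si](C)(C)CCOC(=O)Oc1ccc(/C=C/C(=O)C[C@@H](O)CCc2ccc(O[Si](C)(C)C(C)(C)C)cc2)cc1 | intermediate
16 | 4-[(1E,5S)-5-(tert-butyldimethylsilyloxy)-7-[4-(tert-butyldimethylsilyloxy)phenyl]-3-oxohept-1-enyl]phenyl 2-(trimethylsilyl)ethyl carbonate | C[Si](C)(C)CCOC(=O)Oc1ccc(/C=C/C(=O)C[C@@H](O[Si](C)(C)C(C)(C)C)CCc2ccc(O[Si](C)(C)C(C)(C)C)cc2)cc1 | intermediate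
17 | 4-[(1E,3R,5S)-5-(tert-butyldimethylsilyloxy)-7-[4-(tert-butyldimethylsilyloxy)phenyl]-3-hydroxyhept-1-enyl]phenyl 2-(trimethylsilyl)ethyl carbonate | C[Si](C)(C)CCOC(=O)Oc1ccc(/C=C/[C@H](O)C[C@@H](O[Si](C)(C)C(C)(C)C)CCc2ccc(O[Si](C)(C)C(C)(C)C)cc2)cc1 | intermediate
18 | mixed ethyl ketal of 7 with the (3R)-oxygen of 17, ketal carbon unassigned (not isolated) | CCOC(C)(O[C@@H](/C=C/c1ccc(OC(=O)OCC[Si](C)(C)C)cc1)C[C@@H](O[Si](C)(C)C(C)(C)C)CCc1ccc(O[Si](C)(C)C(C)(C)C)cc1)c1c(O[Si](C(C)C)(C(C)C)C(C)C)cc(OC)c2c(=O)ccoc12 | intermediate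
19 | 8-[1-[(1E,3R,5S)-heptenyloxy]vinyl]chromone: allyl vinyl ether from 7 and 17 (not isolated) | C=C(O[C@@H](/C=C/c1ccc(OC(=O)OCC[Si](C)(C)C)cc1)C[C@@H](O[Si](C)(C)C(C)(C)C)CCc1ccc(O[Si](C)(C)C(C)(C)C)cc1)c1c(O[Si](C(C)C)(C(C)C)C(C)C)cc(OC)c2c(=O)ccoc12 | intermediate
20 | 8-[(3R,4E,7S)-7-(tert-butyldimethylsilyloxy)-9-[4-(tert-butyldimethylsilyloxy)phenyl]-3-[4-[[2-(trimethylsilyl)ethoxy]carbonyloxy]phenyl]non-4-enoyl]-5-methoxy-7-(triisopropylsilyloxy)chromen-4-one | COc1cc(O[Si](C(C)C)(C(C)C)C(C)C)c(C(=O)C[C@H](/C=C/C[C@@H](O[Si](C)(C)C(C)(C)C)CCc2ccc(O[Si](C)(C)C(C)(C)C)cc2)c2ccc(OC(=O)OCC[Si](C)(C)C)cc2)c2occc(=O)c12 | intermediate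
21 | 8-[(1S,3R,4E,7S)-7-(tert-butyldimethylsilyloxy)-9-[4-(tert-butyldimethylsilyloxy)phenyl]-1-hydroxy-3-[4-[[2-(trimethylsilyl)ethoxy]carbonyloxy]phenyl]non-4-enyl]-5-methoxy-7-(triisopropylsilyloxy)chromen-4-one | COc1cc(O[Si](C(C)C)(C(C)C)C(C)C)c([C@@H](O)C[C@H](/C=C/C[C@@H](O[Si](C)(C)C(C)(C)C)CCc2ccc(O[Si](C)(C)C(C)(C)C)cc2)c2ccc(OC(=O)OCC[Si](C)(C)C)cc2)c2occc(=O)c12 | intermediate
22 | 4-(tert-butyldimethylsilyloxy)phenylboronic acid | CC(C)(C)[Si](C)(C)Oc1ccc(B(O)O)cc1 | starting material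
23 | (2S)-8-[(1S,3R,4E,7S)-7-(tert-butyldimethylsilyloxy)-9-[4-(tert-butyldimethylsilyloxy)phenyl]-1-hydroxy-3-[4-[[2-(trimethylsilyl)ethoxy]carbonyloxy]phenyl]non-4-enyl]-2-[4-(tert-butyldimethylsilyloxy)phenyl]-5-methoxy-7-(triisopropylsilyloxy)chroman-4-one | COc1cc(O[Si](C(C)C)(C(C)C)C(C)C)c([C@@H](O)C[C@H](/C=C/C[C@@H](O[Si](C)(C)C(C)(C)C)CCc2ccc(O[Si](C)(C)C(C)(C)C)cc2)c2ccc(OC(=O)OCC[Si](C)(C)C)cc2)c2c1C(=O)C[C@@H](c1ccc(O[Si](C)(C)C(C)(C)C)cc1)O2 | intermediate
24 | (2S)-7-hydroxy-8-[(1S,3R,4E,7S)-1,7-dihydroxy-3,9-bis(4-hydroxyphenyl)non-4-enyl]-2-(4-hydroxyphenyl)-5-methoxychroman-4-one | COc1cc(O)c([C@@H](O)C[C@H](/C=C/C[C@@H](O)CCc2ccc(O)cc2)c2ccc(O)cc2)c2c1C(=O)C[C@@H](c1ccc(O)cc1)O2 | target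

Total step count: 13. Longest linear sequence: 8 steps (steps 1–4 and 10–13; equally steps 5, 7–13).

Steps most likely to fail

Step 10. Under the hot acidic conditions the allylic C–O bond of 18 or 19 may ionise, which would give 1,3-shift and loss of chirality transfer, and enol ether 7 may be hydrolysed by adventitious water. The fallback sets out from 7 and 17 and separates ether formation from rearrangement. The mixed ketal 18 would be formed and isolated at 0 °C (PPTS, CH2Cl2), then converted into allyl vinyl ether 19 by silyl triflate–amine cleavage of the ketal (TMSOTf, i-Pr2NEt, CH2Cl2, −20 °C). Vinyl ether 19 would then be rearranged by acid-free thermolysis (toluene, 110 °C, N,O-bis(trimethylsilyl)acetamide as scavenger), rejoining the route at 20. This path forms no compound outside the list (F0).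

Step 12. Insertion into the electron-rich, 8-substituted chromone may be so slow that protodeboronation of 22 outruns arylation, and ligand control may be eroded on the advanced intermediate. The fallback sets out from 5 and moves the arylation ahead of the fragment union. The same Rh-catalysed 1,4-arylation with 22 would be run on the simple chromone to give the (2S)-8-iodoflavanone F1, and Stille coupling with 6 would give the flavanone enol ether F2. Ketal Claisen rearrangement with 17, through the flavanone mixed ketal F3 and the flavanone allyl vinyl ether F4, would give the flavanone diketone F5. Corey–Bakshi–Shibata reduction with (R)-Me-CBS would then have to select the twisted side-chain ketone over the planar, triply oxygen-conjugated ring C ketone, and would rejoin the route at 23.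

Step 7. Enantioface discrimination by the isopinocampheyl ligands may be insufficient in the methyl ketone aldol. The fallback sets out from 12, which would be converted into the trimethylsilyl dienol ether F6 (TMSOTf, Et3N, CH2Cl2, 0 °C). F6 would be added to 10 in a catalytic asymmetric Mukaiyama aldol reaction (N-tosyl-tryptophan-derived B-butyl oxazaborolidinone, 20 mol %, EtCN, −78 °C) to give the O-trimethylsilyl aldol F7. Cleavage of F7 with dilute HCl in THF would rejoin the route at 15.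

Further compounds
F0 | step 10 | none | none
F1 | step 12 | (2S)-2-[4-(tert-butyldimethylsilyloxy)phenyl]-8-iodo-5-methoxy-7-(triisopropylsilyloxy)chroman-4-one | COc1cc(O[Si](C(C)C)(C(C)C)C(C)C)c(I)c2c1C(=O)C[C@@H](c1ccc(O[Si](C)(C)C(C)(C)C)cc1)O2
F2 | step 12 | (2S)-2-[4-(tert-butyldimethylsilyloxy)phenyl]-8-(1-ethoxyvinyl)-5-methoxy-7-(triisopropylsilyloxy)chroman-4-one | COc1cc(O[Si](C(C)C)(C(C)C)C(C)C)c(C(=C)OCC)c2c1C(=O)C[C@@H](c1ccc(O[Si](C)(C)C(C)(C)C)cc1)O2
F3 | step 12 | flavanone mixed ethyl ketal of F2 with the (3R)-oxygen of 17 | COc1cc(O[Si](C(C)C)(C(C)C)C(C)C)c(C(C)(OCC)O[C@@H](/C=C/c3ccc(OC(=O)OCC[Si](C)(C)C)cc3)C[C@@H](O[Si](C)(C)C(C)(C)C)CCc3ccc(O[Si](C)(C)C(C)(C)C)cc3)c2c1C(=O)C[C@@H](c1ccc(O[Si](C)(C)C(C)(C)C)cc1)O2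
F4 | step 12 | flavanone allyl vinyl ether from F2 and 17 | COc1cc(O[Si](C(C)C)(C(C)C)C(C)C)c(C(=C)O[C@@H](/C=C/c3ccc(OC(=O)OCC[Si](C)(C)C)cc3)C[C@@H](O[Si](C)(C)C(C)(C)C)CCc3ccc(O[Si](C)(C)C(C)(C)C)cc3)c2c1C(=O)C[C@@H](c1ccc(O[Si](C)(C)C(C)(C)C)cc1)O2
F5 | step 12 | (2S)-8-[(3R,4E,7S)-7-(tert-butyldimethylsilyloxy)-9-[4-(tert-butyldimethylsilyloxy)phenyl]-3-[4-[[2-(trimethylsilyl)ethoxy]carbonyloxy]phenyl]non-4-enoyl]-2-[4-(tert-butyldimethylsilyloxy)phenyl]-5-methoxy-7-(triisopropylsilyloxy)chroman-4-one | COc1cc(O[Si](C(C)C)(C(C)C)C(C)C)c(C(=O)C[C@H](/C=C/C[C@@H](O[Si](C)(C)C(C)(C)C)CCc2ccc(O[Si](C)(C)C(C)(C)C)cc2)c2ccc(OC(=O)OCC[Si](C)(C)C)cc2)c2c1C(=O)C[C@@H](c1ccc(O[Si](C)(C)C(C)(C)C)cc1)O2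
F6 | step 7 | 4-[(E)-3-(trimethylsilyloxy)buta-1,3-dienyl]phenyl 2-(trimethylsilyl)ethyl carbonate | C=C(O[Si](C)(C)C)/C=C/c1ccc(OC(=O)OCC[Si](C)(C)C)cc1
F7 | step 7 | 4-[(1E,5S)-7-[4-(tert-butyldimethylsilyloxy)phenyl]-3-oxo-5-(trimethylsilyloxy)hept-1-enyl]phenyl 2-(trimethylsilyl)ethyl carbonate | C[Si](C)(C)CCOC(=O)Oc1ccc(/C=C/C(=O)C[C@@H](O[Si](C)(C)C)CCc2ccc(O[Si](C)(C)C(C)(C)C)cc2)cc1
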